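**Plan**

Ring A is numbered C1 (OMe), C2 (Br), C3, C4 (Br), C5, C6 (O-aryl); ring B is the 2,4-dibromophenyl ring.
Retrosynthesis cuts the O-CH3 bond, trades the C2-Br bond for a C2-CO2Me bond (ipso bromodecarboxylation ortho to the C1 oxygen), opens ring A at C2-C3 and C5-C6, and last cuts the CH2-OAr bond of the open chain.
Enabling feature: C1 bears oxygen between C2 and C6, and C4 bears Br between two CH carbons, so ring A is a C6-C1-C2 ketone with two alpha-methylenes joined to the symmetrical C3-C4(Br)-C5 dialdehyde; the ester that activates C2 sits where the second ring A bromine must end up.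
Forward: ring B is bought intact and attached as an aryloxy group to a four-carbon keto ester, ring A is then closed in one [3+3] condensation, and ester-to-bromine exchange and O-methylation finish the target.
Stereochemistry: the target has no stereocentre and no stereogenic double bond, so nothing has to be controlled.

Key step: step 2

Remark on the chemistry: 2-bromomalonaldehyde is taken to react from its enol form, as supplied.

**Route**

Step 1
Reactants: 1 2,4-dibromophenol; 2 methyl 4-chloro-3-oxobutanoate (methyl 4-chloroacetoacetate)
Product: 3 methyl 4-(2,4-dibromophenoxy)-3-oxobutanoate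
Conditions: NaH (2.1 equiv), 1 (1.1 equiv), THF/DMF, 0 °C, slow addition of 2, then 20-50 °C; aq. HCl work-up
Reagents that add atoms: none
Why: Williamson-type SN2 etherification in which one equivalent of base holds the keto ester as its enolate, shielding the ketone, while the 2,4-dibromophenoxide displaces the primary chloride, the standard way to 4-aryloxyacetoacetates.

Step 2
Reactants: 3 methyl 4-(2,4-dibromophenoxy)-3-oxobutanoate; 4 2-bromomalonaldehyde
Product: 6 methyl 5-bromo-3-(2,4-dibromophenoxy)-2-hydroxybenzoate, via Knoevenagel adduct 5 (not isolated)
Conditions: piperidine (0.2 equiv), AcOH (0.2 equiv), MeOH, 20 °C then 65 °C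
Reagents that add atoms: none
Why: Piperidinium acetate activates one formyl group of 4 as an iminium ion, the doubly activated ester-flanked methylene of 3 (future C2) adds and eliminates in a Knoevenagel condensation to give adduct 5 (C2-C3 bond), and the E and Z forms of 5 equilibrate through its vinylogous enol. The aryloxy-bearing methylene (future C6), acidified by the ketone and the ether oxygen, then enolises and attacks the remaining formyl carbon in an intramolecular aldol condensation, a 6-(enolendo)-exo-trig closure that forms C5-C6 and ring A; loss of water and tautomerisation of the resulting 4-bromocyclohexadienone should deliver the phenol. The closest known reaction type is the [3+3] phenol synthesis from 2-substituted malonaldehydes and ketones that carry two alpha-methylene groups, acetoacetates and acetonedicarboxylates among them. No stereocentre is created. The step needs closure through carbon and not through the ketone oxygen, and it needs the bromine to stay: the symmetrical dialdehyde leaves no regiochemical choice, closure through oxygen gives only a reversible 2H-pyranol whereas closure through carbon ends irreversibly in an aromatic ring, and the bromine sits on an sp2 carbon in the predominant enol and enamine forms, which disfavours its displacement.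

Step 3
Reactants: 6 methyl 5-bromo-3-(2,4-dibromophenoxy)-2-hydroxybenzoate
Product: 7 5-bromo-3-(2,4-dibromophenoxy)-2-hydroxybenzoic acid
Conditions: NaOH (4 equiv), THF/MeOH/H2O, 60 °C; then aq. HCl
Reagents that add atoms: sodium hydroxide, [Na+].[OH-]
Why: Saponification of a methyl salicylate by acyl-oxygen cleavage, run with excess hydroxide because the phenoxide slows attack at the ester, under which the aryl bromides and the diaryl ether are inert.

Step 4
Reactants: 7 5-bromo-3-(2,4-dibromophenoxy)-2-hydroxybenzoic acid
Product: 8 2,4-dibromo-6-(2,4-dibromophenoxy)phenol
Conditions: Br2 (1.05 equiv), NaOAc (2 equiv), AcOH/H2O, 20 °C; aq. NaHSO3 quench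
Reagents that add atoms: bromine, BrBr
Why: Ipso bromodecarboxylation of a salicylic acid (electrophilic aromatic substitution with loss of CO2): the other ortho and the para position of the phenol are occupied, so bromine attacks the carboxyl-bearing carbon and the dienone carboxylate rearomatises by decarboxylation, while ring B, an aryl ether with two bromines, is far less reactive toward one equivalent of Br2.

Step 5
Reactants: 8 2,4-dibromo-6-(2,4-dibromophenoxy)phenol
Product: 9 2,4-dibromo-6-(2,4-dibromophenoxy)anisole (1,5-dibromo-3-(2,4-dibromophenoxy)-2-methoxybenzene, the target)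
Conditions: MeI (1.5 equiv), K2CO3 (2 equiv), acetone, 50 °C
Reagents that add atoms: iodomethane, CI
Why: Williamson O-methylation of an acidic, doubly ortho-substituted phenoxide, routine for 2,4,6-trisubstituted halophenols.

**Compound list**

1 | 2,4-dibromophenol | Oc1ccc(Br)cc1Br | starting material
2 | methyl 4-chloro-3-oxobutanoate | COC(=O)CC(=O)CCl | starting material
3 | methyl 4-(2,4-dibromophenoxy)-3-oxobutanoate | COC(=O)CC(=O)COc1ccc(Br)cc1Br | intermediate
4 | 2-bromomalonaldehyde (2-bromopropanedial) | O=CC(Br)C=O | starting material
5 | methyl (2E)-4-bromo-2-[(2,4-dibromophenoxy)acetyl]-5-oxopent-2-enoate (Knoevenagel adduct, racemic at the CHBr carbon) | COC(=O)/C(=C/C(Br)C=O)C(=O)COc1ccc(Br)cc1Br | intermediate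
6 | methyl 5-bromo-3-(2,4-dibromophenoxy)-2-hydroxybenzoate | COC(=O)c1cc(Br)cc(Oc2ccc(Br)cc2Br)c1O | intermediate
7 | 5-bromo-3-(2,4-dibromophenoxy)-2-hydroxybenzoic acid | OC(=O)c1cc(Br)cc(Oc2ccc(Br)cc2Br)c1O | intermediate
8 | 2,4-dibromo-6-(2,4-dibromophenoxy)phenol | Oc1c(Br)cc(Br)cc1Oc1ccc(Br)cc1Br | intermediate
9 | 2,4-dibromo-6-(2,4-dibromophenoxy)anisole | COc1c(Br)cc(Br)cc1Oc1ccc(Br)cc1Br | target

**Step count**

Total steps: 5. Longest linear sequence: 5 steps (1 and 2 to 3, then 6, 7, 8, 9).

**Steps most likely to fail**

Step 2. After the first condensation the open-chain adduct may rest as a stabilised vinylogous enolate or enaminal whose terminal carbon is too weak an electrophile for the C6 enol, so ring closure could stall. Closure through oxygen with displacement of bromide (furan formation of the Feist-Benary kind) or self-condensation of the dialdehyde could then take over. The fallback does not build ring A but starts from an existing benzene ring. It sets out from 1, which is joined to 2-fluorobenzaldehyde by nucleophilic aromatic substitution (K2CO3, DMAc, 140 °C) to give 2-(2,4-dibromophenoxy)benzaldehyde F1. Baeyer-Villiger oxidation of the aldehyde (mCPBA, CH2Cl2, 20 °C; Dakin-type aryl migration) should give 2-(2,4-dibromophenoxy)phenyl formate F2, which is cleaved with aqueous NaOH in MeOH to 2-(2,4-dibromophenoxy)phenol F3. Bromination with Br2 (2 equiv, AcOH, 0-20 °C) is directed by the free hydroxyl to its para and open ortho positions, ring B being deactivated, and comes back to the route at 8, from which step 5 follows.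

Step 1. The phenoxide of 1 is weakly nucleophilic and ortho-substituted, so intermolecular C-alkylation of the chloroacetoacetate enolate by a second molecule of 2 (dimerisation toward succinylsuccinate-type products) may outrun ether formation. The fallback assembles the keto ester from the acid side. It sets out from 1, which is O-alkylated with chloroacetic acid (aq. NaOH, reflux, then HCl) to give (2,4-dibromophenoxy)acetic acid F4. Coupling with Meldrum's acid (DCC, DMAP, CH2Cl2, 0-20 °C) gives the acyl Meldrum's acid 5-[2-(2,4-dibromophenoxy)-1-hydroxyethylidene]-2,2-dimethyl-1,3-dioxane-4,6-dione F5. Heating F5 in MeOH at reflux opens the dioxanedione and expels acetone and carbon dioxide, returning to the route at 3.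

Step 4. Ipso attack at the hindered carboxyl-bearing carbon may be slow enough that bromine is consumed elsewhere, by substitution on ring B ortho to the ether oxygen or by over-bromination of the product phenol to a bromodienone, leaving acid unconverted. The fallback separates loss of CO2 from bromination. It sets out from 7, which undergoes protodecarboxylation (Ag2CO3 10 mol%, AcOH, DMSO, 120 °C) to 4-bromo-2-(2,4-dibromophenoxy)phenol F6. Ordinary ortho-bromination of F6 at its one open activated position (Br2 1.0 equiv, CH2Cl2, 0 °C), which is much faster than attack on ring B, comes back to the route at 8.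

**Further compounds**

F1 | step 2 | 2-(2,4-dibromophenoxy)benzaldehyde | O=Cc1ccccc1Oc1ccc(Br)cc1Br
F2 | step 2 | 2-(2,4-dibromophenoxy)phenyl formate | O=COc1ccccc1Oc1ccc(Br)cc1Br
F3 | step 2 | 2-(2,4-dibromophenoxy)phenol | Oc1ccccc1Oc1ccc(Br)cc1Br
F4 | step 1 | (2,4-dibromophenoxy)acetic acid | OC(=O)COc1ccc(Br)cc1Br
F5 | step 1 | 5-[2-(2,4-dibromophenoxy)-1-hydroxyethylidene]-2,2-dimethyl-1,3-dioxane-4,6-dione | CC1(C)OC(=O)C(=C(O)COc2ccc(Br)cc2Br)C(=O)O1
F6 | step 4 | 4-bromo-2-(2,4-dibromophenoxy)phenol | Oc1ccc(Br)cc1Oc1ccc(Br)cc1Br
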